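**Retrosynthetic overview**

1. Target 15 ⇐ benzyl ether 14 (hydrogenolysis at O8) ⇐ 4-aryl-2H-chromene 13 (oxidation of the C2 methylene to the lactone carbonyl).
2. 13 ⇐ 2-(1-arylallyl)phenol 11 by the O1–C2 disconnection: DDQ dehydrogenation to an ortho-quinone methide, then oxa-6π closure. Ring B is the only ring formed and is formed last; rings A and C are bought.
3. 11 ⇐ cinnamyl aryl ether 9 (aromatic Claisen rearrangement, C4–C4a bond) ⇐ phenol 7 + cinnamyl alcohol 8 (Mitsunobu).
4. 7 ⇐ aldehyde 1: MOM ether, Baeyer–Villiger/Dakin oxidation of CHO to the future O8, benzylation, MOM removal.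
5. Feature (coumarin numbering): C4 is doubly benzylic between ring A (C4a) and ring C, and C2 is bonded only to O1 and C3. C2–C3 can therefore be the vinyl group of a 1-arylallyl unit ortho to the C8a phenol oxygen.

Key step: step 7

Remark on the chemistry: 11 is made and used as the racemate. Its only stereocentre (the future C4) becomes sp2 in step 7, and the target is achiral.

**Route**

Step 1
Reactants: 1 2-hydroxy-4,6-dimethoxybenzaldehyde
Product: 2 2,4-dimethoxy-6-(methoxymethoxy)benzaldehyde
Conditions: MOMCl, iPr2NEt, CH2Cl2, 0 °C to reflux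
Reagents that add atoms: chloromethyl methyl ether (MOMCl), COCCl
Why: O-alkylation of the chelated phenol (MOM ether formation) masks the future O1 oxygen as an acetal that should survive the peracid and the basic benzylation to come.

Step 2
Reactants: 2 2,4-dimethoxy-6-(methoxymethoxy)benzaldehyde
Product: 4 2,4-dimethoxy-6-(methoxymethoxy)phenol, via aryl formate 3 (not isolated)
Conditions: mCPBA, CH2Cl2, 0 °C to rt; then K2CO3 (cat.), MeOH, rt, under Ar
Reagents that add atoms: meta-chloroperoxybenzoic acid (mCPBA), OOC(=O)c1cccc(Cl)c1
Why: Baeyer–Villiger (Dakin-type) oxidation, in which the electron-rich aryl group flanked by two ortho oxygens migrates in preference to hydride to give the formate, which mild methanolysis should cleave without touching the MOM acetal.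

Step 3
Reactants: 4 2,4-dimethoxy-6-(methoxymethoxy)phenol; 5 benzyl bromide
Product: 6 2-(benzyloxy)-1,5-dimethoxy-3-(methoxymethoxy)benzene
Conditions: K2CO3, DMF, rt, under Ar
Reagents that add atoms: none
Why: Williamson ether synthesis on the only free phenol places the benzyl group on the oxygen that becomes O8.

Step 4
Reactants: 6 2-(benzyloxy)-1,5-dimethoxy-3-(methoxymethoxy)benzene
Product: 7 2-(benzyloxy)-3,5-dimethoxyphenol
Conditions: HCl (cat., conc. aq.), MeOH, 50 °C
Reagents that add atoms: none
Why: Acid-catalysed acetal exchange with methanol (MOM cleavage) frees the future O1 phenol, while benzyl and methyl aryl ethers are inert to dilute acid.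

Step 5
Reactants: 7 2-(benzyloxy)-3,5-dimethoxyphenol; 8 (2E)-3-(3,4-dimethoxyphenyl)prop-2-en-1-ol
Product: 9 2-(benzyloxy)-1-{[(2E)-3-(3,4-dimethoxyphenyl)prop-2-en-1-yl]oxy}-3,5-dimethoxybenzene
Conditions: PPh3, DIAD, THF, 0 °C to rt
Reagents that add atoms: none
Why: Mitsunobu etherification, in which the phenoxide displaces the primary allylic oxyphosphonium group at the CH2 carbon, so the E alkene is kept and no unstable cinnamyl halide is needed.

Step 6
Reactants: 9 2-(benzyloxy)-1-{[(2E)-3-(3,4-dimethoxyphenyl)prop-2-en-1-yl]oxy}-3,5-dimethoxybenzene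
Product: 11 racemic 2-(benzyloxy)-6-[1-(3,4-dimethoxyphenyl)prop-2-en-1-yl]-3,5-dimethoxyphenol, via cyclohexadienone 10 (not isolated)
Conditions: PhNEt2, 190 °C, under Ar
Reagents that add atoms: none
Why: Aromatic Claisen rearrangement, a [3,3] shift that joins the aryl-bearing alkene carbon to the only unsubstituted ortho carbon (the future C4a) and is made irreversible by tautomerisation of dienone 10, the new stereocentre being formed without control as the racemate and removed in step 7.

Step 7
Reactants: 11 racemic 2-(benzyloxy)-6-[1-(3,4-dimethoxyphenyl)prop-2-en-1-yl]-3,5-dimethoxyphenol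
Product: 13 8-(benzyloxy)-4-(3,4-dimethoxyphenyl)-5,7-dimethoxy-2H-chromene, via ortho-quinone methide 12 (not isolated)
Conditions: DDQ (1.05 equiv, slow addition), PhH, rt to 60 °C
Reagents that add atoms: none
Why: DDQ should remove hydride from the C–H that is benzylic to both aryl rings and allylic (the future C4), the most hydridic C–H bond of 11, and loss of the phenol proton from the resulting trioxygenated diarylallyl cation gives ortho-quinone methide 12, in which O1, C8a, C4a, C4, C3 and C2 form a 1-oxatriene. Thermal oxa-6π electrocyclisation then joins O1 to the terminal vinyl carbon C2 and restores the aromaticity of ring A; the closest known reaction type is the DDQ dehydrogenative cyclisation of ortho-prenyl, ortho-cinnamyl and ortho-(1-arylallyl) phenols to 2H-chromenes. Ring B is closed at O1–C2 as a six-membered 2H-pyran by a 6π electrocyclic closure (capture of the allyl cation terminus by the phenol oxygen would lead to the same product). No stereocentre is formed, and the racemic centre of 11 is erased. The step needs hydride loss at C4 only and closure on oxygen to the six-membered ring only: the first is secured by the double benzylic and allylic activation, the second because only the isomer of 12 with the vinyl group on the carbonyl side can close, the two geometric isomers being expected to interconvert through the stabilised zwitterion. Over-oxidation of 13 at C2 to a benzopyrylium ion is to be held back by using one equivalent of DDQ in a non-polar solvent from which the hydroquinone precipitates.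

Step 8
Reactants: 13 8-(benzyloxy)-4-(3,4-dimethoxyphenyl)-5,7-dimethoxy-2H-chromene
Product: 14 8-(benzyloxy)-4-(3,4-dimethoxyphenyl)-5,7-dimethoxy-2H-chromen-2-one
Conditions: pyridinium chlorochromate [C5H5NH][CrO3Cl] (4 equiv), Celite, CH2Cl2, reflux
Reagents that add atoms: pyridinium chlorochromate, [O-][Cr](=O)(=O)Cl.c1cc[nH+]cc1
Why: Allylic oxidation by hexavalent chromium of the C2 methylene, which is both allylic and alpha to the ring oxygen, is a known way from 2H-chromenes to coumarins, and the benzyl ether CH2 lacks this double activation and should react more slowly.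

Step 9
Reactants: 14 8-(benzyloxy)-4-(3,4-dimethoxyphenyl)-5,7-dimethoxy-2H-chromen-2-one
Product: 15 8-hydroxy-4-(3,4-dimethoxyphenyl)-5,7-dimethoxy-2H-chromen-2-one (8-hydroxy-5,7,3',4'-tetramethoxy-4-phenylcoumarin)
Conditions: H2 (1 atm), 10% Pd/C, EtOAc, rt, stopped after one equivalent of H2
Reagents that add atoms: none
Why: Catalytic hydrogenolysis of the benzyl aryl ether should be much faster than reduction of the trisubstituted, aryl-conjugated and peri-hindered C3–C4 double bond of the coumarin.

**Compound list**

1 | 2-hydroxy-4,6-dimethoxybenzaldehyde | COc1cc(O)c(C=O)c(OC)c1 | starting material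
2 | 2,4-dimethoxy-6-(methoxymethoxy)benzaldehyde | COCOc1cc(OC)cc(OC)c1C=O | intermediate
3 | 2,4-dimethoxy-6-(methoxymethoxy)phenyl formate (formed in step 2, not isolated) | COCOc1cc(OC)cc(OC)c1OC=O | intermediate
4 | 2,4-dimethoxy-6-(methoxymethoxy)phenol | COCOc1cc(OC)cc(OC)c1O | intermediate
5 | benzyl bromide | BrCc1ccccc1 | starting material
6 | 2-(benzyloxy)-1,5-dimethoxy-3-(methoxymethoxy)benzene | COCOc1cc(OC)cc(OC)c1OCc1ccccc1 | intermediate
7 | 2-(benzyloxy)-3,5-dimethoxyphenol | COc1cc(O)c(OCc2ccccc2)c(OC)c1 | intermediate
8 | (2E)-3-(3,4-dimethoxyphenyl)prop-2-en-1-ol | COc1ccc(/C=C/CO)cc1OC | starting material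
9 | 2-(benzyloxy)-1-{[(2E)-3-(3,4-dimethoxyphenyl)prop-2-en-1-yl]oxy}-3,5-dimethoxybenzene | COc1ccc(/C=C/COc2cc(OC)cc(OC)c2OCc2ccccc2)cc1OC | intermediate
10 | 2-(benzyloxy)-6-[1-(3,4-dimethoxyphenyl)prop-2-en-1-yl]-3,5-dimethoxycyclohexa-2,4-dien-1-one (formed in step 6, not isolated, stereocentres uncontrolled) | C=CC(c1ccc(OC)c(OC)c1)C1C(=O)C(OCc2ccccc2)=C(OC)C=C1OC | intermediate
11 | racemic 2-(benzyloxy)-6-[1-(3,4-dimethoxyphenyl)prop-2-en-1-yl]-3,5-dimethoxyphenol | C=CC(c1ccc(OC)c(OC)c1)c1c(O)c(OCc2ccccc2)c(OC)cc1OC | intermediate
12 | 2-(benzyloxy)-6-[1-(3,4-dimethoxyphenyl)prop-2-en-1-ylidene]-3,5-dimethoxycyclohexa-2,4-dien-1-one, isomer with the vinyl group on the side of the ring carbonyl (formed in step 7, not isolated) | C=C/C(c1ccc(OC)c(OC)c1)=C1\C(=O)C(OCc2ccccc2)=C(OC)C=C1OC | intermediate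
13 | 8-(benzyloxy)-4-(3,4-dimethoxyphenyl)-5,7-dimethoxy-2H-chromene | COc1ccc(C2=CCOc3c(OCc4ccccc4)c(OC)cc(OC)c32)cc1OC | intermediate
14 | 8-(benzyloxy)-4-(3,4-dimethoxyphenyl)-5,7-dimethoxy-2H-chromen-2-one | COc1ccc(-c2cc(=O)oc3c(OCc4ccccc4)c(OC)cc(OC)c23)cc1OC | intermediate
15 | 8-hydroxy-4-(3,4-dimethoxyphenyl)-5,7-dimethoxy-2H-chromen-2-one | COc1ccc(-c2cc(=O)oc3c(O)c(OC)cc(OC)c23)cc1OC | target

**Step count and risks**

Total step count: 9. Longest linear sequence: 9 steps (1 to 15); 5 and 8 are used as bought.

Steps most likely to fail: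

Step 7 (key step). The chromene product may be oxidised further at C2 by DDQ to a benzopyrylium ion. The quinone methide may also dimerise by hetero-Diels–Alder reaction or be trapped by the hydroquinone before it closes. Fallback, setting out from 7 and coming back at 13: ring B would be closed without an oxidant by forming the C4–C4a bond instead. Sonogashira coupling of 4-iodo-1,2-dimethoxybenzene with prop-2-yn-1-ol (PdCl2(PPh3)2, CuI, Et3N) would give 3-(3,4-dimethoxyphenyl)prop-2-yn-1-ol F1. Mitsunobu etherification of 7 with F1 (PPh3, DIAD, THF) would give 2-(benzyloxy)-1-{[3-(3,4-dimethoxyphenyl)prop-2-yn-1-yl]oxy}-3,5-dimethoxybenzene F2. Intramolecular 6-endo hydroarylation of the alkyne under cationic gold catalysis (Ph3PAuNTf2, CH2Cl2, rt), at the only free ortho carbon of the electron-rich ring, should then give 13.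

Step 6. The C–O bond of the doubly electron-rich cinnamyl ether may ionise before the concerted shift, which would lead to the [1,3]-shifted linear cinnamylphenol. Other possible failures are migration to the para position through the OBn-bearing ortho carbon and cyclisation of the product onto its alkene at the high temperature. Fallback, setting out from 7 and coming back at 11: the 1-arylallyl unit would be assembled by two organometallic additions through an ortho-quinone methide. Ortho-formylation of 7 (MgCl2, Et3N, paraformaldehyde, MeCN, reflux) would give 3-(benzyloxy)-2-hydroxy-4,6-dimethoxybenzaldehyde F3. Acylation of the phenol (Boc2O, iPr2NEt, cat. DMAP) would give 2-(benzyloxy)-6-formyl-3,5-dimethoxyphenyl tert-butyl carbonate F4. Addition of 3,4-dimethoxyphenylmagnesium bromide at −78 °C would form the benzylic alkoxide, which takes over the carbonate group and eliminates to the transient 2-(benzyloxy)-6-[(3,4-dimethoxyphenyl)methylidene]-3,5-dimethoxycyclohexa-2,4-dien-1-one F5. Conjugate addition of vinylmagnesium bromide (CH2=CHMgBr) to F5 in the same flask should give 11.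

Step 8. The chromium oxidant may attack the electron-rich rings or the benzyl ether methylene, or C2-oxidised intermediates may ring-open to the enal instead of going on to the lactone. Fallback, setting out from 7 and coming back at 14: the carbonyl would be brought in at the lactone oxidation level. Pechmann condensation of 7 with ethyl 3-(3,4-dimethoxyphenyl)-3-oxopropanoate (CF3CO2H, rt) should form the C4–C4a bond at the only free ortho carbon and the lactone in one operation, giving 14 directly. Any material that loses the benzyl group under the acid would already be 15.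

**Further compounds**

F1 | step 7 | 3-(3,4-dimethoxyphenyl)prop-2-yn-1-ol | COc1ccc(C#CCO)cc1OC
F2 | step 7 | 2-(benzyloxy)-1-{[3-(3,4-dimethoxyphenyl)prop-2-yn-1-yl]oxy}-3,5-dimethoxybenzene | COc1ccc(C#CCOc2cc(OC)cc(OC)c2OCc2ccccc2)cc1OC
F3 | step 6 | 3-(benzyloxy)-2-hydroxy-4,6-dimethoxybenzaldehyde | O=Cc1c(O)c(OCc2ccccc2)c(OC)cc1OC
F4 | step 6 | 2-(benzyloxy)-6-formyl-3,5-dimethoxyphenyl tert-butyl carbonate | O=Cc1c(OC(=O)OC(C)(C)C)c(OCc2ccccc2)c(OC)cc1OC
F5 | step 6 | 2-(benzyloxy)-6-[(3,4-dimethoxyphenyl)methylidene]-3,5-dimethoxycyclohexa-2,4-dien-1-one (not isolated) | COc1ccc(C=C2C(=O)C(OCc3ccccc3)=C(OC)C=C2OC)cc1OC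
F0 | step 8 | none | none
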